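(Readings and results are simulated for an exercise, noise included.)

Substrate is the easy species to follow: the fraction left barely depends on the charge, 67.1% in gamma against 66.6% in zeta at 3.00 min, so one clock read from these runs can be carried to the flask.

| flask | substrate | gas phase | remark | time |
|---|---|---|---|---|
| gamma | 0.050 M | 50 mM (held) | run made earlier |  |
| zeta | 0.075 M | 50 mM (held) | run made earlier |  |
| flask | 0.10 M | 50 mM (held) |  | 3.0 min |

- gamma (time / min: target / %, substrate / %): 0.500: 3.3, 95.2; 1.00: 11.1, 89.4; 1.50: 15.7, 82.4; 2.00: 23.2, 77.5; 2.50: 24.2, 70.5; 3.00: 30.2, 67.1; 4.00: 35.5, 57.4
- zeta (time / min: target / %, substrate / %): 0.200: 0.7, 98.8; 0.500: 4.6, 95.3; 1.00: 9.5, 88.4; 1.50: 16.3, 82.4; 2.00: 21.4, 77.4; 3.00: 31.4, 66.6; 4.00: 37.4, 59.8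

(readings scatter by 1 percentage point)

- amount of target at 3.0 min, in percent of the substrate charged
- the change that raises the amount of target at 3.0 min, in percent of the substrate charged most ("none" if none brings more than 2 percentage points) (birch / ash / none)
- amount of target at 3.0 min, in percent of the substrate charged, after ash

- birch: doubling the transfer coefficient of the gas phase, all else as stated
- ash: doubling the saturation concentration of gas phase, all else as stated

- the analysis behind the earlier runs scatters by 1 percentage point, standard deviation
- at the start none of the gas phase is in solution

The slope of ln(fraction of substrate left) from 0.500 min to 4.00 min, pooled over both runs, gives the pseudo-first-order constant k′, the share of remaining substrate turned per minute at 50 mM gas phase: 0.139 /min. Each run starts without dissolved gas, so the early end is joined to this line: run back through gamma's first reading, it meets the full charge at a lag of 0.146 min, a reading with the scatter of that point. The fraction left is then exp(−k′(t − lag)).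

The ladder starts at the lag, which is much shorter than 3.0 min, so the flask should run at k′ for nearly all of that time. The substrate lifetime, 7.20 min, exceeds 3.0 min, so the flask should still hold 67.3% of its substrate. Behind these comes a shortfall: at 3.00 min substrate plus target fell short of the charge by 2.4 percentage points on average in the earlier runs, a reading with their scatter, and this gap is the thing to watch. Taking the same gap for the flask, this reckoning gives 30.4% target.

Birch, if it halves the lag, should add 0.68 points. Ash, if k′ doubles with dissolved gas (untested) and the gap grows 4-fold, gives 45.3%, a gain of 15 points, more than birch.

The forecast says 30.5% (28% to 33%), ash, and 47% (38% to 53%), holding that birch “removes only the small lag”.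

The flask gives 29.9%. Ash gains 16 points against 1.1 points for birch and reaches 45.6%.

    substrate + dissolved gas → target (k = 0.0486 /M/s)
    gas phase ⇌ dissolved gas, rate k2*(csat - [dissolved gas]) (kL = 0.108 /s)
    dissolved gas → decomposed reagent (k = 0.00139 /s)
    dissolved gas + target → over-reacted product (k = 0.0202 /M/s)

At 3.00 min the flask holds 67.4% substrate against the reckoned 67.3%, and the half-life of substrate by the step to target is 5.0 min, where ln(2)/k′ gives 4.99 min; target is then made 5.42 times faster than it is used up, each step taken net, and it stands at 29.9% beside 2.70% over-reacted product. Read at 12 min, the same flask has a reckoned 19.2% substrate left and actually holds 19.1%, beside 53.3% target.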